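**Retrosynthetic overview**

1. The route rests on ring B, the 5-ylidene-5,6-dihydropyran-2-one (O B1, C=O B2, B3=B4, ylidene carbon B5, CH2 B6). Its exocyclic CH=B5 alkene holds the chain cis to B4 and trans to B6, which is the outcome of anti H/Sn addition to a 2-alkyn-1-ol, and its doubly allylic CH2 makes it base-labile, so it is built last.
2. Ring B is cut at B4–B5 (Stille coupling) and B1–B2 (lactonisation) to give skipped enynol 25 and methyl (Z)-3-iodoacrylate 27; one fluoride step then removes both TES ethers and the TMSE ester.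
3. The enynol comes from allylic bromide 16 and PMB propargyl ether 5 (copper coupling), the Z-chloroalkene from propargylic alcohol 12 (NaAlH2(OCH2CH2OMe)2, then NCS), and the acid side chain from C6 aldehyde 18 (Wittig, then Arndt–Eistert).
4. Ring A (the oxolane) comes from 2-deoxy-D-glucose: sugar C3, C4 and C5 become oxolane C3, C2 and the carbinol carbon unchanged; oxolane C5 is set by alkyllithium addition to the 1,4-lactone and Et3SiH/BF3·OEt2 reduction.
5. Ring order: ring A in step 7, ring B in step 19.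

Key step: step 19

Assumption: the Z hydroxy dienoate 29 is taken to close to the lactone in the flask or on silica gel, as Z-configured 5-hydroxy-2-enoates do; ethylene oxide 6, ylide 19 and the reagents written over the arrows are bought.

**Route**

Step 1
Reactants: 1 2-deoxy-D-glucose
Product: 2 2-deoxy-D-arabino-hexono-1,4-lactone
Conditions: Br2, H2O, rt; then evaporation
Reagents that add atoms: none
Why: Bromine-water oxidation of the aldose hemiacetal gives the aldonic acid, which should settle as the five-membered 1,4-lactone on concentration without touching C3, C4 or C5.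

Step 2
Reactants: 2 2-deoxy-D-arabino-hexono-1,4-lactone
Product: 3 2-deoxy-3,5,6-tris-O-(triethylsilyl)-D-arabino-hexono-1,4-lactone
Conditions: TESCl, imidazole, DMF, 0 °C to rt
Reagents that add atoms: chlorotriethylsilane CC[Si](Cl)(CC)CC
Why: Imidazole-promoted silylation caps all three hydroxyls in one operation and already places the two secondary TES ethers that the key step needs.

Step 3
Reactants: 4 propargyl alcohol
Product: 5 1-methoxy-4-[(prop-2-yn-1-yloxy)methyl]benzene (PMB propargyl ether)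
Conditions: NaH, PMBCl, Bu4NI (cat.), THF, 0 °C to rt
Reagents that add atoms: 4-methoxybenzyl chloride COc1ccc(CCl)cc1
Why: Williamson etherification of the primary alkoxide with a benzylic chloride.

Step 4
Reactants: 5 PMB propargyl ether; 6 ethylene oxide
Product: 7 5-[(4-methoxybenzyl)oxy]pent-3-yn-1-ol
Conditions: n-BuLi, THF, −78 °C; BF3·OEt2; then 6, −78 °C
Reagents that add atoms: none
Why: BF3-promoted opening of the epoxide by the lithium acetylide gives the homopropargylic alcohol, and the PMB ether tolerates the Lewis acid at −78 °C.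

Step 5
Reactants: 7 5-[(4-methoxybenzyl)oxy]pent-3-yn-1-ol
Product: 8 1-{[(5-iodopent-2-yn-1-yl)oxy]methyl}-4-methoxybenzene
Conditions: I2, PPh3, imidazole, CH2Cl2, 0 °C to rt
Reagents that add atoms: iodine II
Why: Appel-type iodination of a primary alcohol by SN2 displacement of the oxyphosphonium group.

Step 6
Reactants: 8 1-{[(5-iodopent-2-yn-1-yl)oxy]methyl}-4-methoxybenzene; 3 tris-TES lactone
Product: 10 2-deoxy-1-C-{5-[(4-methoxybenzyl)oxy]pent-3-yn-1-yl}-3,5,6-tris-O-(triethylsilyl)-D-arabino-hexofuranose (hemiketal; both anomers), via alkyllithium 9 (not isolated)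
Conditions: t-BuLi (2 equiv), Et2O/pentane, −78 °C; then 3, Et2O, −78 °C; aq. NH4Cl
Reagents that add atoms: none
Why: Iodine–lithium exchange gives a primary alkyllithium that adds once to the lactone carbonyl (organolithium addition to an aldonolactone), because the lithium hemiketalate does not collapse before the cold quench; the anomeric centre is removed in the next step.

Step 7
Reactants: 10 hemiketal
Product: 11 (2S,3R,5R)-2-[(1R)-1,2-bis(triethylsilyloxy)ethyl]-5-{5-[(4-methoxybenzyl)oxy]pent-3-yn-1-yl}-3-(triethylsilyloxy)oxolane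
Conditions: Et3SiH, BF3·OEt2, CH2Cl2, −78 °C
Reagents that add atoms: none
Why: Ionic hydrogenation of the lactol: BF3 ionises the hemiketal to the five-membered oxocarbenium ion and Et3SiH should deliver hydride by inside attack on the envelope, cis to the pseudoaxial C3 silyloxy group, which places the chain at oxolane C5 trans to both the C3 oxygen and the C2 side chain (C5 becomes R) and closes ring A.

Step 8
Reactants: 11 PMB ether
Product: 12 (2S,3R,5R)-2-[(1R)-1,2-bis(triethylsilyloxy)ethyl]-5-(5-hydroxypent-3-yn-1-yl)-3-(triethylsilyloxy)oxolane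
Conditions: DDQ, CH2Cl2/pH 7 phosphate buffer, 0 °C
Reagents that add atoms: none
Why: Oxidative cleavage of the PMB ether by DDQ under buffered conditions leaves TES ethers and the alkyne untouched.

Step 9
Reactants: 12 propargylic alcohol
Product: 14 (2S,3R,5R)-2-[(1R)-1,2-bis(triethylsilyloxy)ethyl]-5-[(3Z)-3-chloro-5-hydroxypent-3-en-1-yl]-3-(triethylsilyloxy)oxolane, via cyclic alkenylaluminate 13 (not isolated)
Conditions: NaAlH2(OCH2CH2OMe)2, THF, 0 °C to rt; then NCS, −78 to 0 °C
Reagents that add atoms: N-chlorosuccinimide O=C1CCC(=O)N1Cl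
Why: Hydroxyl-directed trans-hydroalumination of the propargylic alcohol puts hydride on the carbon next to CH2OH and aluminium on the distal carbon in a five-membered alkoxyaluminate, and chlorodealumination with retention gives the Z-chloroalkene with Cl cis to CH2OH.

Step 10
Reactants: 14 allylic alcohol
Product: 16 (2S,3R,5R)-2-[(1R)-1,2-bis(triethylsilyloxy)ethyl]-5-[(3Z)-5-bromo-3-chloropent-3-en-1-yl]-3-(triethylsilyloxy)oxolane, via allylic mesylate 15 (not isolated)
Conditions: Ms2O, Et3N, THF, −20 °C; then LiBr, 0 °C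
Reagents that add atoms: lithium bromide [Li+].[Br-]
Why: Mesylation followed by SN2 bromide displacement at the primary allylic carbon, neutral enough for the TES ethers and without change of alkene geometry.

Step 11
Reactants: 16 allylic bromide; 5 PMB propargyl ether
Product: 17 (2S,3R,5R)-2-[(1R)-1,2-bis(triethylsilyloxy)ethyl]-5-{(3Z)-3-chloro-8-[(4-methoxybenzyl)oxy]oct-3-en-6-yn-1-yl}-3-(triethylsilyloxy)oxolane
Conditions: CuI (cat.), K2CO3, Bu4NBr, DMF, rt
Reagents that add atoms: none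
Why: Copper-catalysed allylation of a terminal alkyne under carbonate and phase-transfer conditions; the copper acetylide should attack the unhindered CH2Br end, not the Cl-bearing γ carbon, giving the skipped enyne before any base-sensitive ester is present.

Step 12
Reactants: 17 tris-TES ether
Product: 18 (2S)-2-[(2S,3R,5R)-5-{(3Z)-3-chloro-8-[(4-methoxybenzyl)oxy]oct-3-en-6-yn-1-yl}-3-(triethylsilyloxy)oxolan-2-yl]-2-(triethylsilyloxy)acetaldehyde
Conditions: (COCl)2, DMSO, CH2Cl2, −78 to −40 °C; then Et3N, −78 °C to rt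
Reagents that add atoms: none
Why: Swern oxidation applied directly to the silyl ether: the chlorosulfonium salt cleaves only the unhindered primary TES ether and the resulting alkoxysulfonium ion gives the aldehyde, while both secondary TES ethers stay and the α-silyloxy centre should not epimerise at low temperature.

Step 13
Reactants: 18 aldehyde; 19 ethyl 2-(triphenylphosphoranylidene)propanoate
Product: 20 ethyl (2E,4R)-4-[(2S,3R,5R)-5-{(3Z)-3-chloro-8-[(4-methoxybenzyl)oxy]oct-3-en-6-yn-1-yl}-3-(triethylsilyloxy)oxolan-2-yl]-2-methyl-4-(triethylsilyloxy)but-2-enoate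
Conditions: CH2Cl2, rt
Reagents that add atoms: none
Why: Wittig olefination with a stabilised α-methyl ylide, which should give the E trisubstituted enoate (ester trans to the carbinol carbon) under non-basic conditions.

Step 14
Reactants: 20 ethyl enoate
Product: 21 (2E,4R)-4-[(2S,3R,5R)-5-{(3Z)-3-chloro-8-[(4-methoxybenzyl)oxy]oct-3-en-6-yn-1-yl}-3-(triethylsilyloxy)oxolan-2-yl]-2-methyl-4-(triethylsilyloxy)but-2-enoic acid
Conditions: LiOH, THF/MeOH/H2O, rt; then dilute HCl to pH 4, 0 °C
Reagents that add atoms: lithium hydroxide [Li+].[OH-]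
Why: Saponification of the ethyl ester; secondary TES ethers and the skipped enyne tolerate aqueous hydroxide at room temperature.

Step 15
Reactants: 21 enoic acid
Product: 23 (3E,5R)-1-diazo-5-[(2S,3R,5R)-5-{(3Z)-3-chloro-8-[(4-methoxybenzyl)oxy]oct-3-en-6-yn-1-yl}-3-(triethylsilyloxy)oxolan-2-yl]-3-methyl-5-(triethylsilyloxy)pent-3-en-2-one, via acid chloride 22 (not isolated)
Conditions: 1-chloro-N,N,2-trimethylprop-1-en-1-amine, CH2Cl2, 0 °C to rt; then CH2N2 (excess), Et2O, 0 °C
Reagents that add atoms: diazomethane C=[N+]=[N-]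
Why: First half of the Arndt–Eistert homologation: the chloroenamine makes the acid chloride without free acid, and acylation of diazomethane gives the diazoketone, the trisubstituted alkene being too hindered for dipolar cycloaddition.

Step 16
Reactants: 23 diazoketone
Product: 24 2-(trimethylsilyl)ethyl (3E,5R)-5-[(2S,3R,5R)-5-{(3Z)-3-chloro-8-[(4-methoxybenzyl)oxy]oct-3-en-6-yn-1-yl}-3-(triethylsilyloxy)oxolan-2-yl]-3-methyl-5-(triethylsilyloxy)pent-3-enoate
Conditions: PhCO2Ag (cat.), Et3N, Me3SiCH2CH2OH, THF, −20 °C to rt, dark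
Reagents that add atoms: 2-(trimethylsilyl)ethanol C[Si](C)(C)CCO
Why: Wolff rearrangement of the α,β-unsaturated diazoketone gives a vinylketene that the alcohol traps with protonation at the α carbon, so the alkene should end up β,γ to the new ester with its E geometry kept.

Step 17
Reactants: 24 PMB ether
Product: 25 2-(trimethylsilyl)ethyl (3E,5R)-5-[(2S,3R,5R)-5-[(3Z)-3-chloro-8-hydroxyoct-3-en-6-yn-1-yl]-3-(triethylsilyloxy)oxolan-2-yl]-3-methyl-5-(triethylsilyloxy)pent-3-enoate
Conditions: DDQ, CH2Cl2/pH 7 phosphate buffer, 0 °C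
Reagents that add atoms: none
Why: Oxidative PMB cleavage by DDQ frees the one hydroxyl the key step needs, without acid, base or fluoride.

Step 18
Reactants: 26 methyl propiolate
Product: 27 methyl (2Z)-3-iodoprop-2-enoate
Conditions: NaI, AcOH, 70 °C
Reagents that add atoms: sodium iodide [Na+].[I-]
Why: Conjugate addition of iodide to the ynoate and protonation anti to iodine (hydroiodination) gives the Z iodoacrylate.

Step 19
Reactants: 25 skipped enynol; 27 methyl (2Z)-3-iodoprop-2-enoate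
Product: 30 2-(trimethylsilyl)ethyl (3E,5R)-5-[(2S,3R,5R)-5-[(3Z,6E)-3-chloro-6-(6-oxo-2H-pyran-3(6H)-ylidene)hex-3-en-1-yl]-3-(triethylsilyloxy)oxolan-2-yl]-3-methyl-5-(triethylsilyloxy)pent-3-enoate, via alkenylstannane 28 (not isolated), via hydroxy dienoate 29 (not isolated)
Conditions: Bu3SnH, [Cp*RuCl]4 (cat.), CH2Cl2, rt; evaporation; then 27, Pd(PPh3)4 (cat.), CuTC (C4H3SCO2Cu), [Bu4N][Ph2PO2], DMF, rt
Reagents that add atoms: none
Why: Bu3SnH adds across the alkyne on the Cp*RuCl fragment, whose chloride ligand hydrogen-bonds the only free hydroxyl, so tin goes to the carbon next to CH2OH and H and Sn end up anti, giving stannane 28 with the chlorodiene chain trans to CH2OH. The closest known reaction types are the hydroxyl-directed ruthenium-catalysed trans-hydrostannation of propargylic alcohols and the copper-assisted Stille coupling of alkenylstannanes with Z-3-iodoacrylates followed by lactonisation. In the second stage tin-to-copper-to-palladium transmetalation (Ph2PO2− takes up the Bu3Sn group) and reductive elimination from divalent palladium form the B5–B4 bond with retention at both alkenes, giving 29. Ring B then closes by 6-exo-trig attack of the B6 hydroxyl on the ester carbonyl (B1–B2 bond, methanol lost), which only the Z enoate allows. No stereocentre is formed; the step needs proximal regioselectivity and anti addition, which fix the E exocyclic alkene, and retention of the Z iodoacrylate geometry, and these are secured by the single free hydroxyl beside the only alkyne and by base-free coupling at room temperature. The alkenyl chloride, the silyl ethers and the TMSE ester should be inert to these reagents.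

Step 20
Reactants: 30 protected target
Product: 31 (3E,5R)-5-[(2S,3R,5R)-5-[(3Z,6E)-3-chloro-6-(6-oxo-2H-pyran-3(6H)-ylidene)hex-3-en-1-yl]-3-hydroxyoxolan-2-yl]-5-hydroxy-3-methylpent-3-enoic acid (target)
Conditions: (Me2N)3S[Me3SiF2] (TASF), H2O, DMF, 0 °C to rt; aq. NaH2PO4
Reagents that add atoms: none
Why: Fluoride-mediated global deprotection: water-buffered TASF cleaves both Si–O bonds and fragments the TMSE ester to ethene, Me3SiF and the carboxylate under near-neutral conditions that should spare ring B.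

**Compound list**

1 | 2-deoxy-D-glucose | O=CC[C@@H](O)[C@H](O)[C@H](O)CO | starting material
2 | 2-deoxy-D-arabino-hexono-1,4-lactone | OC[C@@H](O)[C@H]1OC(=O)C[C@H]1O | intermediate
3 | 2-deoxy-3,5,6-tris-O-(triethylsilyl)-D-arabino-hexono-1,4-lactone | CC[Si](CC)(CC)OC[C@@H](O[Si](CC)(CC)CC)[C@H]1OC(=O)C[C@H]1O[Si](CC)(CC)CC | intermediate
4 | propargyl alcohol | C#CCO | starting material
5 | 1-methoxy-4-[(prop-2-yn-1-yloxy)methyl]benzene | C#CCOCc1ccc(OC)cc1 | intermediate
6 | ethylene oxide | C1CO1 | starting material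
7 | 5-[(4-methoxybenzyl)oxy]pent-3-yn-1-ol | OCCC#CCOCc1ccc(OC)cc1 | intermediate
8 | 1-{[(5-iodopent-2-yn-1-yl)oxy]methyl}-4-methoxybenzene | ICCC#CCOCc1ccc(OC)cc1 | intermediate
9 | {5-[(4-methoxybenzyl)oxy]pent-3-yn-1-yl}lithium | [Li]CCC#CCOCc1ccc(OC)cc1 | intermediate (not isolated)
10 | hemiketal from 9 and 3 (both anomers) | CC[Si](CC)(CC)OC[C@@H](O[Si](CC)(CC)CC)[C@H]1OC(O)(CCC#CCOCc2ccc(OC)cc2)C[C@H]1O[Si](CC)(CC)CC | intermediate
11 | (2S,3R,5R)-2-[(1R)-1,2-bis(triethylsilyloxy)ethyl]-5-{5-[(4-methoxybenzyl)oxy]pent-3-yn-1-yl}-3-(triethylsilyloxy)oxolane | CC[Si](CC)(CC)OC[C@@H](O[Si](CC)(CC)CC)[C@H]1O[C@H](CCC#CCOCc2ccc(OC)cc2)C[C@H]1O[Si](CC)(CC)CC | intermediate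
12 | (2S,3R,5R)-2-[(1R)-1,2-bis(triethylsilyloxy)ethyl]-5-(5-hydroxypent-3-yn-1-yl)-3-(triethylsilyloxy)oxolane | CC[Si](CC)(CC)OC[C@@H](O[Si](CC)(CC)CC)[C@H]1O[C@H](CCC#CCO)C[C@H]1O[Si](CC)(CC)CC | intermediate
13 | sodium cyclic alkoxy(alkenyl)bis(2-methoxyethoxy)aluminate from anti Al–H addition to 12 | [Na+].CC[Si](CC)(CC)OC[C@@H](O[Si](CC)(CC)CC)[C@H]1O[C@H](CCC2=CCO[Al-]2(OCCOC)OCCOC)C[C@H]1O[Si](CC)(CC)CC | intermediate (not isolated)
14 | (2S,3R,5R)-2-[(1R)-1,2-bis(triethylsilyloxy)ethyl]-5-[(3Z)-3-chloro-5-hydroxypent-3-en-1-yl]-3-(triethylsilyloxy)oxolane | CC[Si](CC)(CC)OC[C@@H](O[Si](CC)(CC)CC)[C@H]1O[C@H](CC/C(Cl)=C/CO)C[C@H]1O[Si](CC)(CC)CC | intermediate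
15 | allylic mesylate of 14 | CC[Si](CC)(CC)OC[C@@H](O[Si](CC)(CC)CC)[C@H]1O[C@H](CC/C(Cl)=C/COS(C)(=O)=O)C[C@H]1O[Si](CC)(CC)CC | intermediate (not isolated)
16 | (2S,3R,5R)-2-[(1R)-1,2-bis(triethylsilyloxy)ethyl]-5-[(3Z)-5-bromo-3-chloropent-3-en-1-yl]-3-(triethylsilyloxy)oxolane | CC[Si](CC)(CC)OC[C@@H](O[Si](CC)(CC)CC)[C@H]1O[C@H](CC/C(Cl)=C/CBr)C[C@H]1O[Si](CC)(CC)CC | intermediate
17 | (2S,3R,5R)-2-[(1R)-1,2-bis(triethylsilyloxy)ethyl]-5-{(3Z)-3-chloro-8-[(4-methoxybenzyl)oxy]oct-3-en-6-yn-1-yl}-3-(triethylsilyloxy)oxolane | CC[Si](CC)(CC)OC[C@@H](O[Si](CC)(CC)CC)[C@H]1O[C@H](CC/C(Cl)=C/CC#CCOCc2ccc(OC)cc2)C[C@H]1O[Si](CC)(CC)CC | intermediate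
18 | (2S)-2-[(2S,3R,5R)-5-{(3Z)-3-chloro-8-[(4-methoxybenzyl)oxy]oct-3-en-6-yn-1-yl}-3-(triethylsilyloxy)oxolan-2-yl]-2-(triethylsilyloxy)acetaldehyde | O=C[C@@H](O[Si](CC)(CC)CC)[C@H]1O[C@H](CC/C(Cl)=C/CC#CCOCc2ccc(OC)cc2)C[C@H]1O[Si](CC)(CC)CC | intermediate
19 | ethyl 2-(triphenylphosphoranylidene)propanoate | CCOC(=O)C(C)=P(c1ccccc1)(c1ccccc1)c1ccccc1 | starting material
20 | ethyl (2E,4R)-enoate (Wittig product of 18) | C/C(=C\[C@@H](O[Si](CC)(CC)CC)[C@H]1O[C@H](CC/C(Cl)=C/CC#CCOCc2ccc(OC)cc2)C[C@H]1O[Si](CC)(CC)CC)C(=O)OCC | intermediate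
21 | (2E,4R)-enoic acid from 20 | C/C(=C\[C@@H](O[Si](CC)(CC)CC)[C@H]1O[C@H](CC/C(Cl)=C/CC#CCOCc2ccc(OC)cc2)C[C@H]1O[Si](CC)(CC)CC)C(=O)O | intermediate
22 | acid chloride of 21 | C/C(=C\[C@@H](O[Si](CC)(CC)CC)[C@H]1O[C@H](CC/C(Cl)=C/CC#CCOCc2ccc(OC)cc2)C[C@H]1O[Si](CC)(CC)CC)C(Cl)=O | intermediate (not isolated)
23 | (3E,5R)-1-diazo-pent-3-en-2-one from 22 | C/C(=C\[C@@H](O[Si](CC)(CC)CC)[C@H]1O[C@H](CC/C(Cl)=C/CC#CCOCc2ccc(OC)cc2)C[C@H]1O[Si](CC)(CC)CC)C(=O)C=[N+]=[N-] | intermediate
24 | 2-(trimethylsilyl)ethyl (3E,5R)-pent-3-enoate, PMB ether | C/C(=C\[C@@H](O[Si](CC)(CC)CC)[C@H]1O[C@H](CC/C(Cl)=C/CC#CCOCc2ccc(OC)cc2)C[C@H]1O[Si](CC)(CC)CC)CC(=O)OCC[Si](C)(C)C | intermediate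
25 | skipped enynol (key-step precursor) | C/C(=C\[C@@H](O[Si](CC)(CC)CC)[C@H]1O[C@H](CC/C(Cl)=C/CC#CCO)C[C@H]1O[Si](CC)(CC)CC)CC(=O)OCC[Si](C)(C)C | intermediate
26 | methyl propiolate | C#CC(=O)OC | starting material
27 | methyl (2Z)-3-iodoprop-2-enoate | COC(=O)/C=C\I | intermediate
28 | (3Z,6Z)-3-chloro-8-hydroxy-7-(tributylstannyl)octa-3,6-dienyl compound (tin cis to the chain) | C/C(=C\[C@@H](O[Si](CC)(CC)CC)[C@H]1O[C@H](CC/C(Cl)=C/C/C=C(\[Sn](CCCC)(CCCC)CCCC)CO)C[C@H]1O[Si](CC)(CC)CC)CC(=O)OCC[Si](C)(C)C | intermediate (not isolated)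
29 | (3Z,6E,8Z)-3-chloro-7-(hydroxymethyl)-10-methoxy-10-oxodeca-3,6,8-trienyl compound | C/C(=C\[C@@H](O[Si](CC)(CC)CC)[C@H]1O[C@H](CC/C(Cl)=C/C/C=C(\C=C/C(=O)OC)CO)C[C@H]1O[Si](CC)(CC)CC)CC(=O)OCC[Si](C)(C)C | intermediate (not isolated)
30 | fully protected target (ring B closed; two TES ethers, TMSE ester) | C/C(=C\[C@@H](O[Si](CC)(CC)CC)[C@H]1O[C@H](CC/C(Cl)=C/C/C=C2\C=CC(=O)OC2)C[C@H]1O[Si](CC)(CC)CC)CC(=O)OCC[Si](C)(C)C | intermediate
31 | (3E,5R)-5-[(2S,3R,5R)-5-[(3Z,6E)-3-chloro-6-(6-oxo-2H-pyran-3(6H)-ylidene)hex-3-en-1-yl]-3-hydroxyoxolan-2-yl]-5-hydroxy-3-methylpent-3-enoic acid | C/C(=C\[C@@H](O)[C@H]1O[C@H](CC/C(Cl)=C/C/C=C2\C=CC(=O)OC2)C[C@H]1O)CC(=O)O | target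

**Step count**

Total: 20 steps. Longest linear sequence: 17 steps (4 → 5 → 7 → 8 → 10 → 11 → 12 → 14 → 16 → 17 → 18 → 20 → 21 → 23 → 24 → 25 → 30 → 31); the sugar line from 1 is 16 steps.

**Steps most likely to fail**

Step 19. The hindered alkenylstannane bearing an α-CH2OH group may lose tin by protodestannation before it transmetalates, and slow coupling leaves time for the skipped diene to drift into conjugation. The fallback sets out from 25 and comes back at 30. The trans-hydrostannation is kept, but stannane 28 is isolated and treated with I2 in CH2Cl2 at −78 °C, which should give the (Z)-alkenyl iodide F1 with retention. Separately, radical hydrostannation of methyl propiolate 26 with Bu3SnH gives methyl (Z)-3-(tributylstannyl)acrylate F2 after separation of isomers. Stille coupling of F1 with F2 (Pd2(dba)3, AsPh3, CuI, DMF, rt) then passes through hydroxy dienoate 29, which lactonises to 30. The tin now sits on the small, unhindered partner.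

Step 7. BF3·OEt2 may cleave the primary TES ether or the PMB ether before hydride transfer, and the oxocarbenium ion may lose a proton to give an enol ether. The fallback sets out from 2 and comes back at 11, using groups that resist the Lewis acid:
- 2,2-Dimethoxypropane and TsOH in acetone give 2-deoxy-5,6-O-isopropylidene-D-arabino-hexono-1,4-lactone F3.
- TBSCl and imidazole give its 3-O-tert-butyldimethylsilyl ether F4.
- Alkyllithium 9 adds at −78 °C to give hemiketal F5.
- Et3SiH and BF3·OEt2 at −78 °C give the acetonide- and TBS-protected oxolane F6 by the same ionic hydrogenation.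
- Aqueous HCl in MeOH/THF removes acetonide and TBS ether to give the (2S,3R,5R)-oxolane triol F7.
- TESCl and imidazole convert F7 into 11.

Step 16 (with its partner step 15). Diazomethane may add as a dipole to the conjugated alkene, and during ketene trapping the new β,γ-alkene may migrate into conjugation or lose its E geometry. The fallback sets out from 20 and comes back at 24, replacing the diazoketone by a decarboxylative carbonylation of an allylic carbonate. Reduction of 20 with i-Bu2AlH in CH2Cl2 at −78 °C gives the (E)-allylic alcohol F8. Acylation with 4-nitrophenyl 2-(trimethylsilyl)ethyl carbonate and DMAP gives the allylic 2-(trimethylsilyl)ethyl carbonate F9. Pd(OAc)2, PPh3 and CO in THF at 50 °C should then ionise F9, lose CO2, insert CO at the CH2 terminus of the π-allyl and capture the liberated 2-(trimethylsilyl)ethoxide, giving 24.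

**Further compounds**

F1 | step 19 | (Z)-alkenyl iodide from iododestannylation of 28 (iodine cis to the chain) | C/C(=C\[C@@H](O[Si](CC)(CC)CC)[C@H]1O[C@H](CC/C(Cl)=C/C/C=C(\I)CO)C[C@H]1O[Si](CC)(CC)CC)CC(=O)OCC[Si](C)(C)C
F2 | step 19 | methyl (Z)-3-(tributylstannyl)acrylate | CCCC[Sn](CCCC)(CCCC)/C=C\C(=O)OC
F3 | step 7 | 2-deoxy-5,6-O-isopropylidene-D-arabino-hexono-1,4-lactone | CC1(C)OC[C@@H](O1)[C@H]2OC(=O)C[C@H]2O
F4 | step 7 | 3-O-tert-butyldimethylsilyl ether of F3 | CC1(C)OC[C@@H](O1)[C@H]2OC(=O)C[C@H]2O[Si](C)(C)C(C)(C)C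
F5 | step 7 | hemiketal from 9 and F4 (both anomers) | CC1(C)OC[C@@H](O1)[C@H]2OC(O)(CCC#CCOCc3ccc(OC)cc3)C[C@H]2O[Si](C)(C)C(C)(C)C
F6 | step 7 | acetonide- and TBS-protected (2R,3R,5R)-oxolane | CC1(C)OC[C@@H](O1)[C@H]2O[C@H](CCC#CCOCc3ccc(OC)cc3)C[C@H]2O[Si](C)(C)C(C)(C)C
F7 | step 7 | (2S,3R,5R)-2-[(1R)-1,2-dihydroxyethyl]-5-{5-[(4-methoxybenzyl)oxy]pent-3-yn-1-yl}oxolan-3-ol | OC[C@@H](O)[C@H]1O[C@H](CCC#CCOCc2ccc(OC)cc2)C[C@H]1O
F8 | step 16 | (E)-allylic alcohol from reduction of 20 | C/C(=C\[C@@H](O[Si](CC)(CC)CC)[C@H]1O[C@H](CC/C(Cl)=C/CC#CCOCc2ccc(OC)cc2)C[C@H]1O[Si](CC)(CC)CC)CO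
F9 | step 16 | allylic 2-(trimethylsilyl)ethyl carbonate of F8 | C/C(=C\[C@@H](O[Si](CC)(CC)CC)[C@H]1O[C@H](CC/C(Cl)=C/CC#CCOCc2ccc(OC)cc2)C[C@H]1O[Si](CC)(CC)CC)COC(=O)OCC[Si](C)(C)C
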